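Read at 2.08 d, Monday's and Tuesday's runs are past their fast rise, and that is the time to reckon from. End groups J pair off irreversibly into E, or meet end groups G to give links X and by-product Z, and that second step can run back.

| flask | J | G | remark | time |
|---|---|---|---|---|
| Monday's | 0.0050 M | 10 mM | run made earlier |  |
| Tuesday's | 0.020 M | 10 mM | run made earlier |  |
| flask | 0.010 M | 10.0 mM |  | 15 d |

| run | time / d | X / % | J / % |
|---|---|---|---|
| Monday's | 0.104 | 63.5 | 12.9 |
| Monday's | 0.500 | 72.3 | 3.4 |
| Monday's | 2.08 | 74.3 | 2.6 |
| Monday's | 10.0 | 68.4 | 0.2 |
| Tuesday's | 0.104 | 32.3 | 9.6 |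
| Tuesday's | 0.500 | 35.9 | 3.1 |
| Tuesday's | 2.08 | 32.2 | 2.4 |
| Tuesday's | 10.0 | 23.1 | 0.6 |

(standard deviation of a reading: 1 percentage point)

- a species is counted by the J in it: one E counts as two
- the earlier runs were read with a standard deviation of 1 percentage point
- steps thought possible: 2 J -> E; J + G <-> X + Z

- the best time, 15 d at the latest, for X
- the amount of X, in percent of the J charged, at that time
- the first time at which X reaches 17 %, in the same percent

Each X comes with one Z and takes one G. At that time Monday's run therefore gives 16.9 for [X][Z]/([J][G]), and Tuesday's gives 24.3. Their mean, 20.6, is the exchange quotient Q, the mass-action quotient of the reversible step taken at quasi-equilibrium. J is read at 2.6 % and 2.4 % with a scatter of 1 percentage point, so Q is a rough reading. It turns X and G into free J: [J] = [X][Z]/(Q[G]).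

Turn the J charge first. By hand, E forms with J squared and X with J, so a larger charge favours E. The readings show this in the balance left for E at 2.08 d, which rises from 23.1 % on Monday's run to 65.4 % on Tuesday's. X in percent does not show it by itself, since the G charge caps X at 50.0 % of the J on Tuesday's run. Your charge lies midway on a logarithmic scale, so my own rough figure for X is the geometric mean of the highest readings, 74.3 % on Monday's run and 35.9 % on Tuesday's, which is 51.6 %, and Q then leaves free J at 2.68 %.

Turn G next: it stands at 10.0 mM here as on both runs, so no reading shows its effect, but by hand, at equal X, more G leaves less free J.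

Turn time last: free J keeps feeding E, and Monday's X sinks to 68.4 % by 10.0 d.

The forecast gives 0.8 d (0.4 d to 1.6 d), 51 % (47 % to 55 %) and 0.33 h (0.25 h to 0.45 h), holding that “X slowly drains back through J into E after its peak”. Its X lies just under my figure.

    2 J → E (k = 47.0 M⁻¹ h⁻¹)
    J + G ⇌ X + Z (K = 21.0, k = 80.8 M⁻¹ h⁻¹)

The flask gives 0.425 d, 55.8 % and 0.287 h. The best time comes earlier than the forecast's 0.8 d, and X still stands at 43.0 % at 15.0 d. At 0.425 d, Q turns 55.8 % of X and 44.2 % of G into 3.42 % of free J, and this flask holds 3.35 %. The same flask charged with 0.017 M of G shows 59.6 % of X and 65 % of its G at 15.0 d. Q turns these into 1.57 % of free J, and that flask holds 1.51 %.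

(The earlier runs and the new flask are simulated on assumed constants, and the scatter is random.)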